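**Retrosynthetic overview**
- Feature: in the propionyl dienone ring the C(CH3)2 carbon lies between two carbonyl-level ring carbons (a dimethylmalonyl C3 unit); the other three ring carbons (the one bearing the bridge CH2, the ring C=O, the one bearing propionyl) form a 1,3-diketone chain with the propionyl C=O.
- Disconnections, last to first: the CH2 bridge to the acetyl dienone ring (formaldehyde); the aryl–butyryl bond (Friedel–Crafts); the two ring bonds from the CMe2-flanking carbonyl carbons to the arylmethyl-bearing and the propionyl-bearing carbons ([3+3] with dimethylmalonyl dichloride); the diketone chain (aldehyde + acetoacetate + propionyl Weinreb amide).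
- Design point: a plain 1-arylheptane-3,5-dione has two competing α′-CH2 groups, so the arylmethyl-bearing carbon carries a tert-butyl ester that makes it the only second acidic site; the ester leaves as isobutene and CO2 after ring closure.
- Ring order: the arene is bought; the propionyl dienone ring is closed in step 3; the acetyl dienone ring is made separately (step 7) and joined last (step 8).

Key step: step 3

Remark: the target has no stereocentre and no configured double bond, so there is no enantiomer to select; all enol tautomers are treated as one compound and one is drawn.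

Step 1
Reactants: 1 2,4,6-trimethoxybenzaldehyde; 2 tert-butyl 3-oxobutanoate
Product: 4 tert-butyl 3-oxo-2-(2,4,6-trimethoxybenzyl)butanoate (racemic), via benzylidene acetoacetate 3 (not isolated)
Conditions: piperidine (0.1 equiv), AcOH (0.1 equiv), 4 Å MS, toluene, 80 °C; then H2 (1 atm), 10% Pd/C, EtOAc, rt
Reagents that add atoms: none
Why: Knoevenagel condensation at the active methylene of 2, then heterogeneous hydrogenation of the electron-poor trisubstituted C=C; the new C2 stereocentre is formed racemic, which does not matter because step 4 removes it.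

Step 2
Reactants: 4 tert-butyl 3-oxo-2-(2,4,6-trimethoxybenzyl)butanoate; 5 N-methoxy-N-methylpropanamide
Product: 6 tert-butyl 3,5-dioxo-2-(2,4,6-trimethoxybenzyl)heptanoate (racemic)
Conditions: LDA (2.3 equiv), THF, −78 → 0 °C; then 5 (1.2 equiv), −78 → −20 °C; sat. aq. NH4Cl
Reagents that add atoms: none
Why: γ-Acylation of a β-keto ester dianion: LDA removes the C2–H and then a methyl proton, the terminal carbanion adds to the Weinreb amide, and the chelated tetrahedral adduct persists until the quench, so over-addition and proton transfer from the product are avoided.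

Step 3
Reactants: 6 tert-butyl 3,5-dioxo-2-(2,4,6-trimethoxybenzyl)heptanoate; 7 2,2-dimethylpropanedioyl dichloride (dimethylmalonyl dichloride)
Product: 10 tert-butyl 4-hydroxy-3,3-dimethyl-2,6-dioxo-5-propanoyl-1-(2,4,6-trimethoxybenzyl)cyclohex-4-ene-1-carboxylate (racemic), via C2-acylated acid chloride 8 (not isolated), via enol lactone 9 (not isolated)
Conditions: LiHMDS (2.05 equiv), THF, −78 → −40 °C; inverse addition to 7 (1.1 equiv), THF, −78 °C; then Et3N (3 equiv), DMAP (0.2 equiv), −78 °C → rt; cold 1 M HCl work-up
Reagents that add atoms: none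
Why: Proposed new method: two equivalents of LiHMDS remove the C4–H of the diketone and then the C2–H, which the ester makes the next most acidic site while the propionyl CH2 (C6) stays protonated; the terminal, most basic carbon C2 of this bis-enolate attacks one acid chloride of 7, as lithium ester enolates are C-acylated by hindered acid chlorides, and gives 8, whose C2 is quaternary so that no proton transfer can quench unreacted dianion. On warming with Et3N the lithium diketonate of 8 attacks the second acid chloride through its central carbon C4 in a 6-exo-trig C-acylation (enolate C3=C4 endo to the new ring), which forms the second ring bond and closes the carbocycle as its stabilised triketone enolate. Where the enolate oxygen on C3 closes instead (also 6-exo-trig), the exocyclic enol lactone 9 is an activated enol ester that DMAP reopens to an acylpyridinium–diketonate pair and delivers to C4, the O-to-C acyl shift that turns enol esters of 1,3-diones into 2-acyl-1,3-diones. The closest known reaction types are [3+3] cyclisations of 1,3-dicarbonyl dianions or 1,3-bis(silyl enol ethers) with 1,3-dielectrophiles and Claisen-type closures of 3,5,7-triketo acid derivatives to acylphloroglucinols. The step needs C2 over C6 in the first acylation and carbon over oxygen in the second: the ester secures the first by acidity, the acyl-transfer catalyst corrects the second, 7 has no α-hydrogen and cannot form a ketene, and inverse addition keeps each molecule of 7 to one dianion. The only new stereocentre, quaternary C2 (ring C1 of 10), forms racemic and is erased in step 4.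

Step 4
Reactants: 10 tert-butyl 4-hydroxy-3,3-dimethyl-2,6-dioxo-5-propanoyl-1-(2,4,6-trimethoxybenzyl)cyclohex-4-ene-1-carboxylate
Product: 12 3,5-dihydroxy-4,4-dimethyl-2-propanoyl-6-(2,4,6-trimethoxybenzyl)cyclohexa-2,5-dien-1-one, via β-keto acid 11 (not isolated)
Conditions: p-TsOH·H2O (10 mol %), toluene, 80 °C
Reagents that add atoms: none
Why: Acid-catalysed loss of isobutene from the tert-butyl ester gives a carboxylic acid flanked by two ring ketones, which decarboxylates through the enol to the dienone tautomer and removes the racemic quaternary centre; isobutene leaves as a gas and so should not alkylate the electron-rich arene.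

Step 5
Reactants: 12 3,5-dihydroxy-4,4-dimethyl-2-propanoyl-6-(2,4,6-trimethoxybenzyl)cyclohexa-2,5-dien-1-one
Product: 13 3,5-dihydroxy-4,4-dimethyl-2-propanoyl-6-(2,4,6-trihydroxybenzyl)cyclohexa-2,5-dien-1-one
Conditions: BBr3 (8 equiv), CH2Cl2, −78 °C → rt; then MeOH, H2O, 0 °C
Reagents that add atoms: none
Why: Lewis-acid cleavage of aryl methyl ethers (boron–oxygen adduct, then bromide SN2 at methyl); the enolised triketone is held as a boron chelate and is released on hydrolysis.

Step 6
Reactants: 13 3,5-dihydroxy-4,4-dimethyl-2-propanoyl-6-(2,4,6-trihydroxybenzyl)cyclohexa-2,5-dien-1-one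
Product: 14 2-(3-butanoyl-2,4,6-trihydroxybenzyl)-3,5-dihydroxy-4,4-dimethyl-6-propanoylcyclohexa-2,5-dien-1-one
Conditions: butanoyl chloride (1.1 equiv), AlCl3 (4 equiv), PhNO2/CH2Cl2, 0 °C → rt; ice/1 M HCl
Reagents that add atoms: butanoyl chloride, CCCC(Cl)=O
Why: Friedel–Crafts C-acylation of a phloroglucinol: the two free aromatic carbons are equivalent, the first acyl group deactivates the ring against a second, and the dienone ring has no free carbon left.

Step 7
Reactants: 15 1-(2,4,6-trihydroxyphenyl)ethan-1-one
Product: 16 2-acetyl-3,5-dihydroxy-4,4-dimethylcyclohexa-2,5-dien-1-one (acetylfilicinic acid)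
Conditions: NaOMe (4 equiv), MeI (3 equiv), MeOH, 0 °C → rt; 1 M HCl
Reagents that add atoms: iodomethane, CI
Why: Dearomatising geminal C-methylation of an acylphloroglucinol polyanion, a known route to acylfilicinic acids; the second methyl group enters at the already methylated carbon because its enolate is the more nucleophilic site.

Step 8
Reactants: 14 2-(3-butanoyl-2,4,6-trihydroxybenzyl)-3,5-dihydroxy-4,4-dimethyl-6-propanoylcyclohexa-2,5-dien-1-one; 16 2-acetyl-3,5-dihydroxy-4,4-dimethylcyclohexa-2,5-dien-1-one
Product: 17 target trimer (acetyl dienone–CH2–butanoylphloroglucinol–CH2–propanoyl dienone)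
Conditions: 16 (3 equiv), 37% aq. CH2O (2 equiv), 1% aq. KOH, 0 °C → rt, short reaction time; then 1 M HCl
Reagents that add atoms: formaldehyde, C=O
Why: Formaldehyde condensation (hydroxymethylation, loss of water to a methylene-trione, conjugate addition of the second nucleophile), the classical way to methylene-bridged acylphloroglucinols; each partner has one free nucleophilic carbon and the excess of 16 should bias the mixture toward the cross-coupled product.

**Compound list**
1 | 2,4,6-trimethoxybenzaldehyde | COc1cc(OC)c(C=O)c(OC)c1 | starting material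
2 | tert-butyl 3-oxobutanoate | CC(=O)CC(=O)OC(C)(C)C | starting material
3 | tert-butyl 2-acetyl-3-(2,4,6-trimethoxyphenyl)prop-2-enoate (E/Z mixture) | CC(=O)C(=Cc1c(OC)cc(OC)cc1OC)C(=O)OC(C)(C)C | intermediate (not isolated)
4 | tert-butyl 3-oxo-2-(2,4,6-trimethoxybenzyl)butanoate (racemic) | CC(=O)C(Cc1c(OC)cc(OC)cc1OC)C(=O)OC(C)(C)C | intermediate
5 | N-methoxy-N-methylpropanamide | CCC(=O)N(C)OC | starting material
6 | tert-butyl 3,5-dioxo-2-(2,4,6-trimethoxybenzyl)heptanoate (racemic) | CCC(=O)CC(=O)C(Cc1c(OC)cc(OC)cc1OC)C(=O)OC(C)(C)C | intermediate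
7 | 2,2-dimethylpropanedioyl dichloride | CC(C)(C(Cl)=O)C(Cl)=O | starting material
8 | tert-butyl 2-(3-chloro-2,2-dimethyl-3-oxopropanoyl)-3,5-dioxo-2-(2,4,6-trimethoxybenzyl)heptanoate (racemic) | CCC(=O)CC(=O)C(Cc1c(OC)cc(OC)cc1OC)(C(=O)OC(C)(C)C)C(=O)C(C)(C)C(Cl)=O | intermediate (not isolated)
9 | tert-butyl 5,5-dimethyl-4,6-dioxo-2-(2-oxobutylidene)-3-(2,4,6-trimethoxybenzyl)oxane-3-carboxylate (racemic, alkene geometry undefined; formed only as far as oxygen closure competes) | CCC(=O)C=C1OC(=O)C(C)(C)C(=O)C1(Cc2c(OC)cc(OC)cc2OC)C(=O)OC(C)(C)C | intermediate (not isolated)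
10 | tert-butyl 4-hydroxy-3,3-dimethyl-2,6-dioxo-5-propanoyl-1-(2,4,6-trimethoxybenzyl)cyclohex-4-ene-1-carboxylate (racemic) | CCC(=O)C1=C(O)C(C)(C)C(=O)C(Cc2c(OC)cc(OC)cc2OC)(C(=O)OC(C)(C)C)C1=O | intermediate
11 | 4-hydroxy-3,3-dimethyl-2,6-dioxo-5-propanoyl-1-(2,4,6-trimethoxybenzyl)cyclohex-4-ene-1-carboxylic acid (racemic) | CCC(=O)C1=C(O)C(C)(C)C(=O)C(Cc2c(OC)cc(OC)cc2OC)(C(=O)O)C1=O | intermediate (not isolated)
12 | 3,5-dihydroxy-4,4-dimethyl-2-propanoyl-6-(2,4,6-trimethoxybenzyl)cyclohexa-2,5-dien-1-one | COc1cc(OC)cc(OC)c1CC1=C(O)C(C)(C)C(O)=C(C(=O)CC)C1=O | intermediate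
13 | 3,5-dihydroxy-4,4-dimethyl-2-propanoyl-6-(2,4,6-trihydroxybenzyl)cyclohexa-2,5-dien-1-one | CCC(=O)C1=C(O)C(C)(C)C(O)=C(Cc2c(O)cc(O)cc2O)C1=O | intermediate
14 | 2-(3-butanoyl-2,4,6-trihydroxybenzyl)-3,5-dihydroxy-4,4-dimethyl-6-propanoylcyclohexa-2,5-dien-1-one | CCCC(=O)c1c(O)cc(O)c(CC2=C(O)C(C)(C)C(O)=C(C(=O)CC)C2=O)c1O | intermediate
15 | 1-(2,4,6-trihydroxyphenyl)ethan-1-one | CC(=O)c1c(O)cc(O)cc1O | starting material
16 | 2-acetyl-3,5-dihydroxy-4,4-dimethylcyclohexa-2,5-dien-1-one | CC(=O)C1=C(O)C(C)(C)C(O)=CC1=O | intermediate
17 | 2-acetyl-6-{3-butanoyl-5-[(2,6-dihydroxy-3,3-dimethyl-4-oxo-5-propanoylcyclohexa-1,5-dien-1-yl)methyl]-2,4,6-trihydroxybenzyl}-3,5-dihydroxy-4,4-dimethylcyclohexa-2,5-dien-1-one (achiral) | CCCC(=O)c1c(O)c(CC2=C(O)C(C)(C)C(O)=C(C(C)=O)C2=O)c(O)c(CC2=C(O)C(C)(C)C(O)=C(C(=O)CC)C2=O)c1O | target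

**Step count**
Total: 8 steps. Longest linear sequence: 7 steps (steps 1–6 and 8); step 7 is a one-step side branch.

**Steps most likely to fail**

1. Step 3 (Proposed new method). The bis-enolate may be acylated at oxygen or at C4 first, two dianions may be linked through one diacid chloride, or the O-closed lactone may resist the acyl shift. Fallback with known chemistry, setting out from 1 and returning at 12: commercial 1-(2,4,6-trihydroxyphenyl)propan-1-one F1 is gem-dimethylated under the conditions of step 7 (NaOMe, MeI, MeOH) to 3,5-dihydroxy-4,4-dimethyl-2-propanoylcyclohexa-2,5-dien-1-one F2. The free ring carbon of F2 is then alkylated with aldehyde 1 by an organocatalytic reductive Knoevenagel alkylation (L-proline cat., Hantzsch ester, EtOH, rt to 50 °C), which should give 12 directly. This gives up the [3+3] ring synthesis and builds the ring by dearomatisation instead.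

2. Step 8. Formaldehyde may link like partners instead of unlike ones, and the alkaline medium may exchange the methylene bridge already present in 14. Fallback from 16, returning at 17: 16 is aminomethylated with Eschenmoser's salt (CH2Cl2, rt) to 2-acetyl-6-[(dimethylamino)methyl]-3,5-dihydroxy-4,4-dimethylcyclohexa-2,5-dien-1-one F4. Warming F4 with 14 (1,4-dioxane, 60–80 °C, no added base) should expel dimethylamine, generate the methylene-trione at low concentration and let the free aromatic carbon of 14 add to it, so that the one-carbon unit is fixed on one partner before the two meet.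

3. Step 6. Under the Lewis acid the benzylic bridge may be cleaved or exchanged, the phenol next to the bridge may cyclise onto the dienone with loss of water, and O-acylation or double acylation may compete. Fallback from 12, returning at 14: the trimethoxy arene of 12 is acylated first (butanoyl chloride, SnCl4, CH2Cl2, −20 °C) to 2-(3-butanoyl-2,4,6-trimethoxybenzyl)-3,5-dihydroxy-4,4-dimethyl-6-propanoylcyclohexa-2,5-dien-1-one F3, and the three methyl ethers of F3 are then cleaved with BBr3 (CH2Cl2, −78 °C → rt) to 14. Free phenols thus never meet the acylating Lewis acid.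

**Further compounds**
F1 | step 3 | 1-(2,4,6-trihydroxyphenyl)propan-1-one (commercial starting material of the fallback) | CCC(=O)c1c(O)cc(O)cc1O
F2 | step 3 | 3,5-dihydroxy-4,4-dimethyl-2-propanoylcyclohexa-2,5-dien-1-one | CCC(=O)C1=C(O)C(C)(C)C(O)=CC1=O
F3 | step 6 | 2-(3-butanoyl-2,4,6-trimethoxybenzyl)-3,5-dihydroxy-4,4-dimethyl-6-propanoylcyclohexa-2,5-dien-1-one | CCCC(=O)c1c(OC)cc(OC)c(CC2=C(O)C(C)(C)C(O)=C(C(=O)CC)C2=O)c1OC
F4 | step 8 | 2-acetyl-6-[(dimethylamino)methyl]-3,5-dihydroxy-4,4-dimethylcyclohexa-2,5-dien-1-one | CC(=O)C1=C(O)C(C)(C)C(O)=C(CN(C)C)C1=O
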